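**Target:** 3,5-dibromo-2-(3,5-dibromo-2-hydroxyphenoxy)phenol (11), SMILES Oc1cc(Br)cc(Br)c1Oc1cc(Br)cc(Br)c1O.
Atom labels used below: ring A has C1 (OH), C2 (ether O), C3 (Br), C4 (H), C5 (Br), C6 (H); ring B has C1' (ether O), C2' (H), C3' (Br), C4' (H), C5' (Br), C6' (OH). TBS = tert-butyldimethylsilyl.

## The problem

Compound 11 consists of two 3,5-dibromocatechol rings joined head to tail through one oxygen, and it has no stereocentre. In ring A the bridging oxygen is the catechol oxygen flanked by bromine (on C2), whereas in ring B it is the other one (on C1'), so a synthesis must tell apart the two oxygens of each of two otherwise identical rings. The ether oxygen has three ortho neighbours (C3–Br, C1–OH, C6'–OH), and both partners of a direct arylation would be hindered, halogen-deactivated phenols. The bromines of ring A are meta to its free hydroxyl, so they cannot be introduced by late bromination; the four C–Br bonds also exclude metal-catalysed C–O coupling with aryl halides, organolithium reagents and hydrogenolysis. The free bis-phenol is easily oxidised to ortho-quinones, and its phenoxide can close to a dibenzodioxin at high temperature by displacing the C3 bromine, so the phenols should stay masked until a mild last step. The feature that allows the arylation to be avoided is the substituent sequence of ring B: the run C2'(H)–C3'(Br)–C4'(H)–C5'(Br) is C6–C5–C4–C3 of 3,5-dibromo-2H-pyran-2-one (7), and the adjacent pair C1'(O)–C6'(O) is the α-carbon and the carboxyl carbon of an aryloxyacetic ester. Ring B can therefore be built around an ether oxygen that was attached to C1' while that carbon was still an sp3 CH2 group.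

## Retrosynthesis

**11 from 10.** The two O–Si bonds are cut. Silyl ethers are preferred to methyl ethers because they fall to fluoride at 0 °C, which avoids BBr3 and avoids heating a phenoxide that could close to a dibenzodioxin. Compound 10 is no simpler than 11, but it is the form in which the bis-phenol survives the thermal key step. The forward reaction only has to be cold and buffered.

**10 from 6 and 7.** Two C–C bonds of ring B are cut, C1'–C2' and C5'–C6'. This leaves pyranone 7 (C2'–C5' with both bromines) and ketene silyl acetal 6 (C1' and C6' with both oxygens, the ether bond to ring A already in place).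
- Against the neighbouring benzannulations: a Danheiser benzannulation of an aryl ynol ether would place the two oxygens 1,3 and a carbene-complex benzannulation 1,4. The target needs them 1,2, which an ester-derived ketene acetal carries by construction.
- Against building ring A in the same way: the aryloxy group would then sit on the ketal carbon and would be the group expelled on aromatisation. Ring B is therefore the one to build.
- The precursors are one monoaryl ester derivative and one small heterocycle, and no electrophilic bromination of ring B is needed.
- The forward reaction must add in one orientation only, lose CO2 and lose methanol.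

**6 from 5.** The O–Si bonds of the ketene acetal and of the ring A silyl ether are cut. One operation with two equivalents of base and silyl chloride should protect the phenol and form the ketene acetal together, which saves a separate protection step. Compound 5 is a stable phenol ester. The forward reaction must silylate on oxygen and use a base that leaves the C–Br bonds alone.

**5 from 3 (through 4).** The C1–O bond of ring A is traced back to a C1–CHO bond by Baeyer–Villiger oxidation and cleavage of formate 4. The formyl group is a latent hydroxyl at the one position of ring A that bromination chemistry cannot reach (meta to both bromines). The forward reaction needs aryl rather than hydride migration.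

**3 from 1 and 2.** The O–CH2 bond is cut, an SN2 alkylation of the phenoxide of 1 by methyl bromoacetate (2). Aldehyde 1 already has the bromines ortho and para to the oxygen that becomes the ether oxygen. Alkylating before the second oxygen exists differentiates the two catechol oxygens of ring A without any selective protection. The hindered diaryl ether bond is thereby made as a bond to a primary carbon.

## Roads not taken

**Alternative 1:** the obvious cut is the diaryl ether bond C1'–O between two finished brominated rings. 2,4-Dibromo-6-methoxyphenol A1 would be O-arylated with (3,5-dibromo-2-methoxyphenyl)boronic acid A2 under Chan–Lam conditions (Cu(OAc)2, pyridine, air) to the bis(methyl ether) A3, and BBr3 would give 11. The variant with an ortho-formyl aryl fluoride, SNAr and Dakin oxidation belongs to the same cut. This route is short, and in step count it is at least equal to the chosen one. Its weakness is that the whole difficulty rests on one intermolecular arylation of a phenoxide that is flanked by Br and OMe and made weakly nucleophilic by two bromines, with an aryl partner that is itself ortho-substituted. Metal-mediated variants with aryl halides have four C–Br bonds to choose from, and the SNAr variant has bromines ortho and para to its activating group that compete with fluoride. The chosen plan makes the same C–O bond by SN2 at a primary carbon and never requires a hindered phenoxide to attack an arene.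

**Alternative 2:** the same C1'–O bond is cut but formed by oxidation, in the manner of a biomimetic phenol coupling. 2,4,6-Tribromophenol A4 would be oxidised at an anode in the presence of A1 to the ortho-quinol ether dienone A5 (attack of the phenol oxygen of A1 on a bromine-bearing ortho carbon of the phenoxonium ion). Zinc reduction with loss of bromide would give mono-methyl ether A6, and BBr3 would give 11. Against it: A1 is the more electron-rich phenol, is oxidised at the lower potential and would form its own ortho-quinone monoketal. The phenoxonium ion of A4 also carries bromine at the para carbon, where attack leads to para-linked ethers and poly(phenylene oxide)s. Homo-coupling of each partner competes. Nothing in the substrates decides which oxygen attacks which carbon, whereas in the chosen plan the connectivity is fixed by covalent bonds before ring B exists.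

**Alternative 3:** the ether is again formed at an sp3 carbon, but ring B is taken from a carbocycle. The phenoxide of A1 would displace chloride from 2-chlorocyclohexan-1-one A7 to give α-aryloxy ketone A8 (racemic); aromatising bromination with excess Br2 would give A6, and BBr3 would give 11. Against it:
- Ring B must be oxidised by four electrons and brominated twice in the presence of ring A, whose methoxy group still activates C6.
- Bromination at the aryloxy-bearing α-carbon gives an α-bromo ether that can ionise and expel the phenol, which breaks the very bond just made.
- A secondary α-chloro ketone with a hindered phenoxide invites elimination and Favorskii chemistry.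
- The bromine positions of ring B would rest on directing effects.

Pyranone 7 instead delivers four ring carbons that reach the aromatic oxidation level by loss of CO2 and methanol, with both bromines already attached.

Key step: step 4

Assumption: pyranone 7 is taken as a catalogue compound, and the (Z) geometry drawn for 6 and the configurations of 8 and 9 are left open because these centres are lost on aromatisation.

## Route

Step 1
Reactants: 1 3,5-dibromo-2-hydroxybenzaldehyde (3,5-dibromosalicylaldehyde); 2 methyl bromoacetate
Product: 3 methyl 2-(2,4-dibromo-6-formylphenoxy)acetate
Conditions: K2CO3, DMF, 20–40 °C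
Reagents that add atoms: none
Why: Williamson ether synthesis (SN2); the acidic, di-ortho-substituted phenoxide is a weak nucleophile but the primary α-bromo ester is a very reactive electrophile, and the low temperature is meant to keep the product from aldol closure onto its formyl group.

Step 2
Reactants: 3 methyl 2-(2,4-dibromo-6-formylphenoxy)acetate
Product: 5 methyl 2-(2,4-dibromo-6-hydroxyphenoxy)acetate, via aryl formate 4 (not isolated)
Conditions: mCPBA, CH2Cl2, 0 → 40 °C; then Et3N (cat.), MeOH, 0 °C; dilute HCl wash
Reagents that add atoms: 3-chloroperoxybenzoic acid (mCPBA), OOC(=O)c1cccc(Cl)c1
Why: Baeyer–Villiger (Dakin-type) oxidation of an ortho-alkoxybenzaldehyde, in which the oxygen-substituted aryl group should migrate to give formate 4; aryl formates are cleaved by methanol under mild base, and the methyl ester is unchanged in methanol.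

Step 3
Reactants: 5 methyl 2-(2,4-dibromo-6-hydroxyphenoxy)acetate
Product: 6 tert-butyl{[(Z)-2-(2,4-dibromo-6-{[tert-butyl(dimethyl)silyl]oxy}phenoxy)-1-methoxyethenyl]oxy}dimethylsilane (O-methyl O-TBS ketene acetal of the ester, ring A hydroxyl as TBS ether)
Conditions: TBSCl (2.5 equiv), LiN(SiMe3)2 (2.2 equiv), THF–DMPU, −78 → 20 °C; pentane, filtration under Ar, used crude
Reagents that add atoms: tert-butyldimethylsilyl chloride (TBSCl), CC(C)(C)[Si](C)(C)Cl
Why: Standard formation of an ester-derived ketene silyl acetal (as for an Ireland–Claisen substrate): the first equivalent of base gives the phenoxide, the second the chelated α-aryloxy ester enolate, and both are silylated on oxygen in the polar cosolvent; the amide base does not undergo halogen–metal exchange with the C–Br bonds.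

Step 4
Reactants: 6 ketene silyl acetal (as in step 3); 7 3,5-dibromo-2H-pyran-2-one
Product: 10 tert-butyl[3,5-dibromo-2-(3,5-dibromo-2-{[tert-butyl(dimethyl)silyl]oxy}phenoxy)phenoxy]dimethylsilane (bis-TBS ether of 11), via bicyclic lactone cycloadduct 8 (not isolated), via cyclohexadiene ketal 9 (not isolated)
Conditions: 6 (1.5 equiv), xylene, 4 Å MS, 110 °C then 140 °C, Ar
Reagents that add atoms: none
Why: The electron-poor diene C3–C6 of pyranone 7 and the electron-rich, trioxygenated alkene of 6 should combine in an inverse-electron-demand Diels–Alder reaction, in which the nucleophilic CH(OAr) carbon of 6 bonds to C6 of 7 (the vinylogous acyl position next to the ring oxygen) and the ketal carbon bonds to the bromine-bearing C3, giving bridged lactone 8. Retro-Diels–Alder loss of CO2 from 8 gives cyclohexadiene 9, whose methyl silyl ketal carbon is conjugated with the diene, so ionisation of methoxide to an O-silyl arenium ion and loss of the neighbouring proton (net elimination of methanol) should aromatise it to 10. The closest known reaction type is the aryl annulation of 2-pyranones with 1,1-dialkoxyalkenes, which gives aryl ethers by the same sequence of cycloaddition, CO2 loss and alcohol loss, together with the cycloadditions of 7 itself with enol ethers, which place the oxygen-bearing carbon next to the CBr bridgehead. Ring B is closed by an intermolecular (4+2) cycloaddition that forms C1'–C2' and C5'–C6' at once, and the lactone bridge is only transient. No stereocentre survives, so the geometry of 6 and the endo or exo course of the addition need no control. The selectivity that matters is the orientation of the addition, and it is secured by the polarisation of both partners: two oxygen donors on the ketal carbon against one weakly donating, bromine-deactivated aryloxy group make CH(OAr) the nucleophilic end of 6, and C6 is the electrophilic end of 7; the reverse orientation would put the ether oxygen next to CBr on ring B. The aryl ether oxygen cannot be lost in the aromatisation, because only a substituent on the ketal carbon can leave together with the single hydrogen on the neighbouring carbon, and whether methanol or silanol leaves, or the ketal collapses to the dienone and tautomerises, every path leads to 11 after step 5. Molecular sieves and an excess of 6 are meant to keep the methanol set free from protonating unreacted ketene acetal.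

Step 5
Reactants: 10 bis-TBS ether of 11
Product: 11 3,5-dibromo-2-(3,5-dibromo-2-hydroxyphenoxy)phenol
Conditions: Bu4NF, AcOH, THF, 0 °C
Reagents that add atoms: none
Why: Fluoride cleavage of aryl silyl ethers; the acetic acid buffer and low temperature should keep the phenoxide from closing to a dibenzodioxin by displacing the C3 bromine and from air oxidation.

## Compound list

1 | 3,5-dibromo-2-hydroxybenzaldehyde | O=Cc1cc(Br)cc(Br)c1O | starting material
2 | methyl bromoacetate | COC(=O)CBr | starting material
3 | methyl 2-(2,4-dibromo-6-formylphenoxy)acetate | COC(=O)COc1c(Br)cc(Br)cc1C=O | intermediate
4 | methyl 2-[2,4-dibromo-6-(formyloxy)phenoxy]acetate | COC(=O)COc1c(Br)cc(Br)cc1OC=O | intermediate (not isolated)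
5 | methyl 2-(2,4-dibromo-6-hydroxyphenoxy)acetate | COC(=O)COc1c(Br)cc(Br)cc1O | intermediate
6 | tert-butyl{[(Z)-2-(2,4-dibromo-6-{[tert-butyl(dimethyl)silyl]oxy}phenoxy)-1-methoxyethenyl]oxy}dimethylsilane | CO/C(O[Si](C)(C)C(C)(C)C)=C/Oc1c(Br)cc(Br)cc1O[Si](C)(C)C(C)(C)C | intermediate
7 | 3,5-dibromo-2H-pyran-2-one | O=C1OC=C(Br)C=C1Br | starting material
8 | 4,7-dibromo-6-(2,4-dibromo-6-{[tert-butyl(dimethyl)silyl]oxy}phenoxy)-5-{[tert-butyl(dimethyl)silyl]oxy}-5-methoxy-2-oxabicyclo[2.2.2]oct-7-en-3-one (racemic diastereomer mixture, configuration left open) | O=C1OC2C(Br)=CC1(Br)C(OC)(O[Si](C)(C)C(C)(C)C)C2Oc1c(Br)cc(Br)cc1O[Si](C)(C)C(C)(C)C | intermediate (not isolated)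
9 | tert-butyl{[2,4-dibromo-6-(2,4-dibromo-6-{[tert-butyl(dimethyl)silyl]oxy}phenoxy)-1-methoxycyclohexa-2,4-dien-1-yl]oxy}dimethylsilane (racemic diastereomer mixture, configuration left open) | COC1(O[Si](C)(C)C(C)(C)C)C(Oc2c(Br)cc(Br)cc2O[Si](C)(C)C(C)(C)C)C=C(Br)C=C1Br | intermediate (not isolated)
10 | tert-butyl[3,5-dibromo-2-(3,5-dibromo-2-{[tert-butyl(dimethyl)silyl]oxy}phenoxy)phenoxy]dimethylsilane | CC(C)(C)[Si](C)(C)Oc1c(Br)cc(Br)cc1Oc1c(Br)cc(Br)cc1O[Si](C)(C)C(C)(C)C | intermediate
11 | 3,5-dibromo-2-(3,5-dibromo-2-hydroxyphenoxy)phenol | Oc1cc(Br)cc(Br)c1Oc1cc(Br)cc(Br)c1O | target

## Step count and risks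

Total step count: 5. Longest linear sequence: 5 steps (1 → 3 → 5 → 6 → 10 → 11); pyranone 7 enters at step 4.

**Step 4 (key step).** The most likely failure is a cycloaddition too slow to compete with loss of the ketene acetal. The bonding carbon of 6 carries a di-ortho-substituted aryloxy group, and at 110–140 °C the acetal is consumed by the methanol that product formation sets free, by traces of water and by an O-to-C silyl shift. Addition in the reverse orientation, or conjugate addition at C6 of 7 followed by opening of the pyranone instead of ring closure, are the other risks. The fallback gives up the ring construction and joins two finished rings; it sets out from 1 and comes back at 11. The potassium phenoxide of 1 displaces fluoride (ortho to the formyl group) from 2,4-dibromo-6-fluorobenzaldehyde F1 (K2CO3, DMF, 80 °C) to give 3,5-dibromo-2-(3,5-dibromo-2-formylphenoxy)benzaldehyde F2. A double Baeyer–Villiger oxidation with mCPBA gives 3,5-dibromo-2-[3,5-dibromo-2-(formyloxy)phenoxy]phenyl formate F3, and methanolysis with a trace of Et3N gives 11.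

**Step 3.** Incomplete O-silylation of the lithium phenoxide at low temperature, C-silylation or Claisen self-condensation of the ester enolate, and hydrolysis of the ketene acetal on handling are the likely failures, because a phenoxide and an enolate must both be trapped in one flask. The fallback ties the ester back as a lactone, so that no strong base and no separate phenol protection are needed; it sets out from 5 and comes back at 11. Acid-catalysed lactonisation (TsOH, toluene, reflux, removal of methanol) gives 5,7-dibromo-2,3-dihydro-1,4-benzodioxin-2-one F4. Soft enolisation of this aryl ester (TBSOTf, Et3N, CH2Cl2, 0 °C) gives the cyclic ketene silyl acetal tert-butyl[(5,7-dibromo-1,4-benzodioxin-2-yl)oxy]dimethylsilane F5. Cycloaddition with 7 under the conditions of step 4 follows; here aromatisation should expel the ring A aryloxide from the ketal carbon (a far better leaving group than silanolate) and open the dioxin ring, giving 3,5-dibromo-2-(3,5-dibromo-2-{[tert-butyl(dimethyl)silyl]oxy}phenoxy)phenol F6. Two equivalents of F5 are used, because the phenol formed takes a silyl group from F5; that portion appears as 10. Fluoride as in step 5 converts F6 and any 10 to 11.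

**Step 2.** Hydride instead of aryl migration in the peracid adduct would give the carboxylic acid. The two bromines make the ring electron-poor, and the alkoxy oxygen, flanked by Br and CHO, is twisted out of conjugation. The fallback oxidises before alkylating; it sets out from 1 and comes back at 5. Dakin oxidation of 1 (H2O2, NaOH), where the free ortho-phenoxide makes aryl migration reliable, gives 3,5-dibromobenzene-1,2-diol F7. Mono-alkylation with 2 using NaHCO3 in DMF at 40 °C then gives 5: the bromine-flanked hydroxyl is the more acidic one, so its phenoxide forms and reacts first.

**Step 1.** Intramolecular aldol condensation of the acidic OCH2 group of 3 onto the ortho formyl group (closure to a benzofuran) under carbonate, or a slow alkylation that invites heating and thereby this closure, are the likely failures. The fallback sets out from 1 and comes back at 3: Mitsunobu etherification of 1 with methyl glycolate (PPh3, DIAD, THF, 0 °C). It activates the alcohol instead of deprotonating the phenol, so no base is present that could enolise 3; it makes no new compound.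

## Further compounds

F1 | step 4 | 2,4-dibromo-6-fluorobenzaldehyde (purchased building block) | O=Cc1c(F)cc(Br)cc1Br
F2 | step 4 | 3,5-dibromo-2-(3,5-dibromo-2-formylphenoxy)benzaldehyde | O=Cc1cc(Br)cc(Br)c1Oc1cc(Br)cc(Br)c1C=O
F3 | step 4 | 3,5-dibromo-2-[3,5-dibromo-2-(formyloxy)phenoxy]phenyl formate | O=COc1cc(Br)cc(Br)c1Oc1cc(Br)cc(Br)c1OC=O
F4 | step 3 | 5,7-dibromo-2,3-dihydro-1,4-benzodioxin-2-one | O=C1COc2c(Br)cc(Br)cc2O1
F5 | step 3 | tert-butyl[(5,7-dibromo-1,4-benzodioxin-2-yl)oxy]dimethylsilane | CC(C)(C)[Si](C)(C)OC1=COc2c(Br)cc(Br)cc2O1
F6 | step 3 | 3,5-dibromo-2-(3,5-dibromo-2-{[tert-butyl(dimethyl)silyl]oxy}phenoxy)phenol | CC(C)(C)[Si](C)(C)Oc1c(Br)cc(Br)cc1Oc1c(Br)cc(Br)cc1O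
F7 | step 2 | 3,5-dibromobenzene-1,2-diol | Oc1cc(Br)cc(Br)c1O
F0 | step 1 | none | none
A1 | alternative 1 | 2,4-dibromo-6-methoxyphenol | COc1cc(Br)cc(Br)c1O
A2 | alternative 1 | (3,5-dibromo-2-methoxyphenyl)boronic acid | COc1c(Br)cc(Br)cc1B(O)O
A3 | alternative 1 | 1,5-dibromo-2-(2,4-dibromo-6-methoxyphenoxy)-3-methoxybenzene | COc1cc(Br)cc(Br)c1Oc1cc(Br)cc(Br)c1OC
A4 | alternative 2 | 2,4,6-tribromophenol | Oc1c(Br)cc(Br)cc1Br
A5 | alternative 2 | 2,4,6-tribromo-6-(2,4-dibromo-6-methoxyphenoxy)cyclohexa-2,4-dien-1-one (racemic) | O=C1C(Br)=CC(Br)=CC1(Br)Oc1c(Br)cc(Br)cc1OC
A6 | alternative 2 | 2,4-dibromo-6-(2,4-dibromo-6-methoxyphenoxy)phenol | COc1cc(Br)cc(Br)c1Oc1cc(Br)cc(Br)c1O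
A7 | alternative 3 | 2-chlorocyclohexan-1-one (racemic) | O=C1CCCCC1Cl
A8 | alternative 3 | 2-(2,4-dibromo-6-methoxyphenoxy)cyclohexan-1-one (racemic) | COc1cc(Br)cc(Br)c1OC1CCCCC1=O
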